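**Plan**

Numbering: bicycloheptane carbons C1–C7 (C1, C5 bridgeheads; C2 spiro carbon; C6 the CMe2 bridge; C7 the CH2 bridge); pyran atoms O1', C3', C4', C4a', C8a'.
Retrosynthetic cuts: (i) the C3'–H and C4'–H bonds (hydrogenation of a spiro-2H-pyran); (ii) O1'–C2 (oxa-6π) and C1–C2 (radical 6-exo-dig) in one cascade, back to an alkyne-extended alkylidene β-triketone; (iii) C3'–C4' (zinc acetylide conjugate addition); (iv) the cyclobutane comes from α-pinene by C2=C3 cleavage and Baeyer–Villiger excision of the acetyl carbon.
Enabling feature: C2 is the enol-ether carbon of a pyran fused to the β-triketone. Written as a 1-oxatriene with a C2≡C3' alkyne, the C4'=C4a' alkylidene triketone relays acceptor character to C2, which lies six atoms from a radical at C1 across the cis-1,3-disubstituted cyclobutane (C1, C5, C6, C7).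
Forward ring order: cyclobutane (chiral pool), then the C1–C2–C3–C4–C5 bridge of the bicyclo[3.1.1]heptane, then the pyran, then alkene reduction. The helpers (xanthate, extra unsaturation) leave in the last two steps.
Stereochemistry: C5 from (1R,5R)-α-pinene; C1 forced cis by the bridge; C2 by electrocyclisation on the face remote from the C6 bridge; C4' by hydrogenation from the C3 side.

Key step: step 10

Assumption: syncarpic acid is taken as a purchasable building block, and the alkylidene triketone made from it is used crude because such acceptors are reactive.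

**Step 1**
Reactants: 1 (1R,5R)-(+)-α-pinene
Product: 2 2-[(1S,3S)-3-acetyl-2,2-dimethylcyclobutyl]acetic acid (cis-pinonic acid)
Conditions: RuCl3·xH2O (2 mol%), NaIO4 (4 equiv), CCl4/MeCN/H2O, 20 °C
Reagents that add atoms: sodium periodate [Na+].[O-]I(=O)(=O)=O; water O
Why: RuO4 formed in the flask cleaves the trisubstituted C2=C3 alkene to ketone and acid (a standard degradation of α-pinene), leaving the cis-1,3-disubstituted gem-dimethylcyclobutane and both stereocentres untouched.

**Step 2**
Reactants: 2 2-[(1S,3S)-3-acetyl-2,2-dimethylcyclobutyl]acetic acid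
Product: 3 2-[(1S,3S)-3-(acetyloxy)-2,2-dimethylcyclobutyl]acetic acid
Conditions: mCPBA (2 equiv), CH2Cl2, 20 °C, dark
Reagents that add atoms: mCPBA OOC(=O)c1cccc(Cl)c1
Why: Baeyer–Villiger oxidation of the methyl ketone, in which the secondary cyclobutyl carbon migrates in preference to methyl and with retention, so the ring carbon that becomes the radical centre now bears oxygen.

**Step 3**
Reactants: 3 2-[(1S,3S)-3-(acetyloxy)-2,2-dimethylcyclobutyl]acetic acid
Product: 4 (1S,3R)-3-(2-hydroxyethyl)-2,2-dimethylcyclobutan-1-ol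
Conditions: LiAlH4 (3 equiv), THF, 0 °C to reflux; H2O work-up
Reagents that add atoms: none
Why: LiAlH4 reduces the acid to the primary alcohol and cleaves the acetate, giving the diol without touching either ring stereocentre.

**Step 4**
Reactants: 4 (1S,3R)-3-(2-hydroxyethyl)-2,2-dimethylcyclobutan-1-ol
Product: 5 2-[(1R,3S)-3-hydroxy-2,2-dimethylcyclobutyl]ethyl 4-methylbenzenesulfonate
Conditions: TsCl (1.05 equiv), Et3N, DMAP (cat.), CH2Cl2, −10 to 0 °C
Reagents that add atoms: 4-toluenesulfonyl chloride Cc1ccc(cc1)S(=O)(=O)Cl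
Why: Sulfonylation should be selective for the primary hydroxyl because the ring hydroxyl is secondary and flanked by the quaternary carbon.

**Step 5**
Reactants: 5 2-[(1R,3S)-3-hydroxy-2,2-dimethylcyclobutyl]ethyl 4-methylbenzenesulfonate
Product: 6 (1S,3R)-3-(but-3-yn-1-yl)-2,2-dimethylcyclobutan-1-ol
Conditions: lithium acetylide–ethylenediamine complex (4 equiv), DMSO (1 M), 20 °C
Reagents that add atoms: lithium acetylide [Li+].[C-]#C
Why: SN2 displacement of the primary tosylate by acetylide adds the two alkyne carbons (future C2 and C3'); excess acetylide at high concentration should outrun etherification by the ring alkoxide.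

**Step 6**
Reactants: 6 (1S,3R)-3-(but-3-yn-1-yl)-2,2-dimethylcyclobutan-1-ol
Product: 7 O-[(1S,3R)-3-(but-3-yn-1-yl)-2,2-dimethylcyclobutyl] S-methyl carbonodithioate
Conditions: NaH (1.1 equiv), imidazole (cat.), THF, 0 °C; CS2; then MeI
Reagents that add atoms: carbon disulfide S=C=S; iodomethane CI
Why: Standard xanthate formation (alkoxide, CS2, S-methylation) places a Barton–McCombie radical precursor on the hindered ring hydroxyl without any substitution at that carbon.

**Step 7**
Reactants: 8 syncarpic acid (2,2,4,4-tetramethylcyclohexane-1,3,5-trione); 9 isobutyraldehyde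
Product: 10 2,2,4,4-tetramethyl-6-(2-methylpropylidene)cyclohexane-1,3,5-trione
Conditions: pyrrolidine (10 mol%), AcOH (10 mol%), 9 (3 equiv), CH2Cl2, 4 Å molecular sieves, 20 °C; short silica plug, used at once
Reagents that add atoms: none
Why: Knoevenagel condensation of the cyclic β-triketone with the aldehyde gives the alkylidene triketone, and the excess of aldehyde should suppress the bis-adduct.

**Step 8**
Reactants: 7 O-[(1S,3R)-3-(but-3-yn-1-yl)-2,2-dimethylcyclobutyl] S-methyl carbonodithioate; 10 2,2,4,4-tetramethyl-6-(2-methylpropylidene)cyclohexane-1,3,5-trione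
Product: 11 O-[(1S,3R)-3-[5-(2-hydroxy-3,3,5,5-tetramethyl-4,6-dioxocyclohex-1-en-1-yl)-6-methylhept-3-yn-1-yl]-2,2-dimethylcyclobutyl] S-methyl carbonodithioate (both epimers at the propargylic carbon)
Conditions: Zn(OTf)2 (1.2 equiv), Et3N (1.5 equiv), toluene, 20 to 40 °C; aqueous NH4Cl
Reagents that add atoms: none
Why: The zinc acetylide formed from the terminal alkyne adds in conjugate fashion to the doubly activated alkylidene, as known for alkylidene Meldrum's acids; the new propargylic centre (C4') forms as both epimers, which does not matter because it becomes sp2 in step 9.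

**Step 9**
Reactants: 11 the propargylic β-triketone enol from step 8
Product: 12 O-[(1S,3R)-2,2-dimethyl-3-[6-methyl-5-(3,3,5,5-tetramethyl-2,4,6-trioxocyclohexylidene)hept-3-yn-1-yl]cyclobutyl] S-methyl carbonodithioate
Conditions: DDQ (1.2 equiv), 1,4-dioxane, 25 to 60 °C
Reagents that add atoms: none
Why: DDQ should abstract hydride from the tertiary C4'–H, which is propargylic and attached to the enol carbon (the dehydrogenation known for 2-allyl and 2-benzyl enolised 1,3-dicarbonyls), and loss of the enol proton gives the tetrasubstituted alkylidene triketone in conjugation with the alkyne.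

**Step 10**
Reactants: 12 the enyne-trione xanthate from step 9
Product: 15 (1S,2S,5R)-4'-isopropyl-6,6,6',6',8',8'-hexamethylspiro[bicyclo[3.1.1]heptane-2,2'-chromene]-5',7'(6'H,8'H)-dione, via allenyl enol 13 (not isolated), via 1-oxatriene 14 (not isolated)
Conditions: Bu3SnH (1.3 equiv, syringe pump, 6 h), Et3B (0.3 equiv)/air, toluene (0.005 M), 25 °C; no heating on work-up
Reagents that add atoms: none
Why: Proposed new method: thiophilic addition of Bu3Sn• to the xanthate and β-scission of its C–O bond release a secondary cyclobutyl radical at C1, a nucleophilic radical that should add 6-exo-dig to C2, the alkyne carbon that is the δ-terminus of the doubly acylated enyne; the closest known reaction types are the Barton–McCombie-initiated Giese cyclisation of alkyl radicals onto ynones and alkylidene malonates and the oxa-6π-electrocyclisation of 1-oxatrienes in the formal [3+3] synthesis of 2H-pyrans from 1,3-diones. The allenyl radical, delocalised onto the tricarbonyl unit, is reduced by Bu3SnH to allenyl enol 13, a [1,5]-hydrogen shift from the enol oxygen to the central allene carbon C3' gives 1-oxatriene 14, and disrotatory closure of O1' onto C2 gives 15. Ring closures: the C1–C2–C3–C4–C5 bridge of the bicyclo[3.1.1]heptane by 6-exo-dig radical attack, the pyran by thermal oxa-6π-electrocyclisation. Stereocentres: C1 can bond only on the face that carries the C5 side chain, so the configuration of the xanthate carbon is erased and the cis bridge is enforced by the tether; C2 is set by approach of the carbonyl oxygen to the face of the exocyclic C2=C3' bond remote from the gem-dimethyl bridge C6, the face used in additions to β-pinene. Selectivity needed: radical generation must beat stannyl addition to the acceptor, cyclisation must beat reduction and 1,5-hydrogen transfer from C3, and the spiro centre must not equilibrate by electrocyclic ring opening; these are addressed by the fast thiophilic addition, slow addition of the hydride, the polarity-matched activated acceptor and ambient temperature.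

**Step 11**
Reactants: 15 the spiro-2H-pyran from step 10
Product: 16 (1S,2S,4'R,5R)-4'-isopropyl-6,6,6',6',8',8'-hexamethyl-3',4'-dihydrospiro[bicyclo[3.1.1]heptane-2,2'-chromene]-5',7'(6'H,8'H)-dione (target)
Conditions: H2 (4 atm), 5% Rh on Al2O3, EtOAc, 20 °C
Reagents that add atoms: none
Why: Heterogeneous hydrogenation should add H2 syn to the only reactive alkene (C3'=C4'; the tetrasubstituted vinylogous ester alkene and the hindered ketones are inert) from the pyran face flanked by the C3 methylene and not by bridgehead C1 and its C6 bridge, which places isopropyl cis to C1 as in the target; Rh on Al2O3 is chosen to limit hydrogenolysis of the allylic C2–O bond.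

**Compound list**

1 | (1R,5R)-(+)-α-pinene | CC1=CC[C@@H]2C[C@H]1C2(C)C | starting material
2 | 2-[(1S,3S)-3-acetyl-2,2-dimethylcyclobutyl]acetic acid | CC(=O)[C@H]1C[C@@H](CC(=O)O)C1(C)C | intermediate
3 | 2-[(1S,3S)-3-(acetyloxy)-2,2-dimethylcyclobutyl]acetic acid | CC(=O)O[C@H]1C[C@@H](CC(=O)O)C1(C)C | intermediate
4 | (1S,3R)-3-(2-hydroxyethyl)-2,2-dimethylcyclobutan-1-ol | OCC[C@@H]1C[C@H](O)C1(C)C | intermediate
5 | 2-[(1R,3S)-3-hydroxy-2,2-dimethylcyclobutyl]ethyl 4-methylbenzenesulfonate | Cc1ccc(cc1)S(=O)(=O)OCC[C@@H]1C[C@H](O)C1(C)C | intermediate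
6 | (1S,3R)-3-(but-3-yn-1-yl)-2,2-dimethylcyclobutan-1-ol | C#CCC[C@@H]1C[C@H](O)C1(C)C | intermediate
7 | O-[(1S,3R)-3-(but-3-yn-1-yl)-2,2-dimethylcyclobutyl] S-methyl carbonodithioate | C#CCC[C@@H]1C[C@H](OC(=S)SC)C1(C)C | intermediate
8 | syncarpic acid (2,2,4,4-tetramethylcyclohexane-1,3,5-trione) | CC1(C)C(=O)CC(=O)C(C)(C)C1=O | starting material
9 | isobutyraldehyde | CC(C)C=O | starting material
10 | 2,2,4,4-tetramethyl-6-(2-methylpropylidene)cyclohexane-1,3,5-trione | CC(C)C=C1C(=O)C(C)(C)C(=O)C(C)(C)C1=O | intermediate
11 | O-[(1S,3R)-3-[5-(2-hydroxy-3,3,5,5-tetramethyl-4,6-dioxocyclohex-1-en-1-yl)-6-methylhept-3-yn-1-yl]-2,2-dimethylcyclobutyl] S-methyl carbonodithioate (both epimers at the propargylic carbon) | CC(C)C(C#CCC[C@@H]1C[C@H](OC(=S)SC)C1(C)C)C1=C(O)C(C)(C)C(=O)C(C)(C)C1=O | intermediate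
12 | O-[(1S,3R)-2,2-dimethyl-3-[6-methyl-5-(3,3,5,5-tetramethyl-2,4,6-trioxocyclohexylidene)hept-3-yn-1-yl]cyclobutyl] S-methyl carbonodithioate | CC(C)C(C#CCC[C@@H]1C[C@H](OC(=S)SC)C1(C)C)=C1C(=O)C(C)(C)C(=O)C(C)(C)C1=O | intermediate
13 | 5-hydroxy-2,2,6,6-tetramethyl-4-[3-methyl-1-[(1S,5R)-6,6-dimethylbicyclo[3.1.1]heptan-2-ylidene]but-1-en-2-yl]cyclohex-4-ene-1,3-dione (allenyl enol, allene axis undefined) | CC(C)C(=C=C1CC[C@@H]2C[C@H]1C2(C)C)C1=C(O)C(C)(C)C(=O)C(C)(C)C1=O | intermediate
14 | 2,2,4,4-tetramethyl-6-[1-[(1S,5R)-6,6-dimethylbicyclo[3.1.1]heptan-2-ylidene]-3-methylbutan-2-ylidene]cyclohexane-1,3,5-trione (1-oxatriene) | CC(C)C(C=C1CC[C@@H]2C[C@H]1C2(C)C)=C1C(=O)C(C)(C)C(=O)C(C)(C)C1=O | intermediate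
15 | (1S,2S,5R)-4'-isopropyl-6,6,6',6',8',8'-hexamethylspiro[bicyclo[3.1.1]heptane-2,2'-chromene]-5',7'(6'H,8'H)-dione | CC(C)C1=C[C@]2(CC[C@@H]3C[C@H]2C3(C)C)OC2=C1C(=O)C(C)(C)C(=O)C2(C)C | intermediate
16 | (1S,2S,4'R,5R)-4'-isopropyl-6,6,6',6',8',8'-hexamethyl-3',4'-dihydrospiro[bicyclo[3.1.1]heptane-2,2'-chromene]-5',7'(6'H,8'H)-dione | CC(C)[C@H]1C[C@]2(CC[C@@H]3C[C@H]2C3(C)C)OC2=C1C(=O)C(C)(C)C(=O)C2(C)C | target

**Totals**

Total steps: 11. Longest linear sequence: 10 steps (steps 1–6, then 8–11).

**Steps most likely to fail**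

Step 10 (proposed new method). Hydrostannation or reduction of the enyne acceptor may outrun radical generation, or the cyclobutyl radical may be reduced or undergo 1,5-hydrogen transfer before the strained bridge closes. The allenyl enol may also isomerise to a furan, or the spiro centre may equilibrate through ring opening of the 2H-pyran. The fallback uses known chemistry and does not rely on the radical closure. It sets out from 8, which is C-acetylated (AcCl, pyridine, then DMAP) to 2-acetylsyncarpic acid F1. Kabbe condensation of F1 with (1S,5R)-nopinone F2 (a chiral-pool ketone; pyrrolidine, MeOH, 60 °C) should give, by aldol condensation and oxa-Michael closure on the face remote from the C6 bridge, spiro pyranone F3. iPrMgCl with CeCl3 (THF, −78 °C) should add to the C4' carbonyl, the only one not flanked by a quaternary carbon, to give tertiary alcohol F4. Dehydration (SOCl2, pyridine, 0 °C) returns to the route at 15.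

Step 9. Hydride abstraction at the propargylic C–H may be slow or unselective, and the electrophilic product may add the hydroquinone. The fallback reverses the order and sets out from 11. Bu3SnH with AIBN (toluene, 80 °C, slow addition) closes the C1–C2 bond 6-exo-dig onto the unactivated alkyne and should give exocyclic alkene F5, in which the tertiary C4'–H is now allylic. DDQ (1,4-dioxane) then performs the well-known oxidative cyclisation of a 2-allyl enolised 1,3-dicarbonyl to a 2H-pyran, returning to the route at 15.

Step 11. Facial selectivity of hydrogen delivery may be poor, and the allylic C2–O bond may undergo hydrogenolysis. The fallback sets C4' and C2 in one cycloaddition instead and sets out from 10. Thermal inverse-electron-demand hetero-Diels–Alder reaction of 10 with (1R,5R)-β-pinene F6 (toluene, 80 °C) forms O1'–C2 and C3'–C4' on the alkene face remote from the C6 bridge and arrives directly at 16. The C4' epimer would have to be removed by chromatography.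

**Further compounds**

F1 | step 10 | 6-acetyl-5-hydroxy-2,2,4,4-tetramethylcyclohex-5-ene-1,3-dione (2-acetylsyncarpic acid) | CC(=O)C1=C(O)C(C)(C)C(=O)C(C)(C)C1=O
F2 | step 10 | (1S,5R)-6,6-dimethylbicyclo[3.1.1]heptan-2-one (nopinone) | O=C1CC[C@@H]2C[C@H]1C2(C)C
F3 | step 10 | (1S,2S,5R)-6,6,6',6',8',8'-hexamethyl-3'H-spiro[bicyclo[3.1.1]heptane-2,2'-chromene]-4',5',7'(6'H,8'H)-trione | O=C1C[C@]2(CC[C@@H]3C[C@H]2C3(C)C)OC2=C1C(=O)C(C)(C)C(=O)C2(C)C
F4 | step 10 | (1S,2S,5R)-4'-hydroxy-4'-isopropyl-6,6,6',6',8',8'-hexamethyl-3',4'-dihydrospiro[bicyclo[3.1.1]heptane-2,2'-chromene]-5',7'(6'H,8'H)-dione (C4' undefined) | CC(C)C1(O)C[C@]2(CC[C@@H]3C[C@H]2C3(C)C)OC2=C1C(=O)C(C)(C)C(=O)C2(C)C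
F5 | step 9 | 5-hydroxy-2,2,6,6-tetramethyl-4-[1-[(1S,5R)-6,6-dimethylbicyclo[3.1.1]heptan-2-ylidene]-3-methylbutan-2-yl]cyclohex-4-ene-1,3-dione | CC(C)C(C=C1CC[C@@H]2C[C@H]1C2(C)C)C1=C(O)C(C)(C)C(=O)C(C)(C)C1=O
F6 | step 11 | (1R,5R)-(+)-β-pinene | C=C1CC[C@@H]2C[C@H]1C2(C)C
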